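The constants come first, and with them the flask:

    G + D ⇌ X + L (K1 = 0.92, k1 = 0.76 L mol⁻¹ s⁻¹)
    J + D ⇌ X + G (K2 = 6.8, k2 = 0.64 L mol⁻¹ s⁻¹)
    Z + D ⇌ X + J (K3 = 3.9, k3 = 0.29 L mol⁻¹ s⁻¹)
    Q ⇌ D, rate k4*(csat - [D]) (k4 = 0.83 s⁻¹, csat = 120 mM)

Z 0.22 M; Q 120 mM (held); time 2.0 min

- J at 2.0 min, in percent of the Z charged
- the change that raises the amount of J at 2.0 min, in percent of the Z charged most ("none" if none brings more than 2 percentage points) (maple / elm / none)
- amount of J at 2.0 min, in percent of the Z charged, after maple

- maple: doubling the transfer coefficient of step 4, all else as stated
- elm: doubling the saturation concentration of Q, all else as stated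

- at the start none of D is dissolved
- run time (flask): 2.0 min

Minutes of the meeting on this flask. I opened by arguing that time is not the difficulty here. D is consumed by the conversion of Z into J with a pseudo-first-order lifetime of 15.7 s as charged, and the gas replaces it within 1.20 s, so I held [D] near the saturation concentration. At that [D], Z has a forward half-life of 0.332 min, and 2.0 min holds 6.02 of them.

I therefore proposed reading J from the ladder at equilibrium, where each rung stands to the one below it as its equilibrium constant times [D]/[X], and each exchange frees one X. A trial [D]/[X] of 0.333 gives 1.61 exchanges per Z. Dividing the saturation concentration by the X so freed gives the exchange ratio 0.339, close to the trial, and J's share at that ratio is 20.9 %.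

The transfer coefficient does not appear in r, so I gave maple the same figure. For elm, which doubles the saturation concentration of Q, a trial [D]/[X] of 0.500 gives 1.93 exchanges, a ratio of 0.566 and J at 13.7 %, which is less than my figure for the flask. My answer to the choice was none.

The forecast was then tabled: 20.8 %, none and 20.6 %, on the ground that “the ladder has nearly relaxed to its X-suppressed equilibrium”.

The flask gives 21.0 %, none and 21.0 %, with maple moving J by 0 percentage points and elm by −6.8 points. J in the flask stands at 20.9 % after 1.00 min and at 21.0 % after 20.0 min. The exchange ratio puts [X] at 0.354 M, and the flask reads 0.353 M at 2.00 min. For the neighbour flask with 0.13 M of Z, the same trial of 0.500 gives an exchange ratio of 0.479 and J at 16.1 %. The computed neighbour flask gives 16.0 %.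

The numbers are invented; the run is a simulation.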